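(The earlier runs and the new flask were generated by integration with constants of no real substance; noise was put on by code.)

The flask held 0.40 M of substrate against 1.00 M of reagent in the second phase, and Tuesday's run is this flask followed so far.

| setting | Tuesday's | Thursday's | flask |
|---|---|---|---|
| substrate | 0.40 M | 0.40 M | 0.40 M |
| reagent in the second phase | 1 M | 0.50 M | 1.00 M |
| remark | the very flask that is asked about, followed so far | run made earlier |  |
| time |  |  | 4.0 min |
| volume of the second phase over the first |  |  | 0.50 |

Tuesday's run (percent of the substrate charged)

| time / s | target / % | substrate / % |
|---|---|---|
| 10.0 | 4 | 98 |
| 12.0 | 0 | 97 |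
| 20.0 | 2 | 97 |
| 30.0 | 11 | 91 |
| 40.0 | 12 | 84 |
| 60.0 | 20 | 74 |
| 80.0 | 30 | 63 |

Thursday's run (percent of the substrate charged)

| time / min | target / % | substrate / % |
|---|---|---|
| 0.500 | 4 | 98 |
| 1.00 | 11 | 86 |
| 1.50 | 19 | 76 |
| 2.50 | 27 | 58 |
| 3.00 | 30 | 48 |
| 4.00 | 29 | 37 |

(readings scatter by 2 percentage points)

- a species is counted by the substrate in it: one side product counts as two
- in the second phase: reagent in the second phase; everything else is in the first
- charges count per volume of the first phase; a concentration in a rate is the amount of a species over the volume of its own phase; every rate counts per litre of the first phase
- on the list of suspects stand: reagent in the reaction phase <-> reagent in the second phase; reagent in the reaction phase + target -> over-reacted product; substrate + target -> side product; substrate + reagent in the reaction phase <-> target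
- the earlier runs hold the two phases in the same ratio of volumes as the flask asked about

- target at 4.0 min, in percent of the substrate charged
- the change that raises the amount of target at 4.0 min, in percent of the substrate charged most ("none" if none brings more than 2 percentage points) (dusk / winter / none)
- amount of target at 4.0 min, in percent of the substrate charged, after winter

In Tuesday's run substrate fell with constant k = 0.432 /min between 40.0 s and 80.0 s, and that line leaves a lag of 15.8 s. Let a be the fraction of substrate left and θ = −ln a. If target is lost with the same constant as substrate (a selectivity factor of 1), integrating its rate gives target = cθe^(−θ) with c = 1, a curve that peaks at θ = 1. The last reading of Tuesday's run gave the yield constant c, target over aθ, as 1.03, a reading with its scatter.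

So, holding k and c, I reckoned θ = 1.61 at 4.0 min and target 33.1%. That θ lies past the peak, and Thursday's run, with half the reagent in the second phase, lost substrate with the smaller constant 0.281 /min between 1.00 min and 4.00 min, so I expected dusk, the doubling of the amount of reagent in the second phase, to lower target. Winter doubles the transfer coefficient of the reagent in the second phase; my assumption that this took the lag to half gave 32.4%, so I answered none.

The forecast, lower than mine, gave 26%, none and 19%, holding that “Anything that speeds the reaction moves further past the peak”.

The flask gave 32.1%, best none (dusk −19 percentage points, winter −3.4 points), and 28.7% after winter.

    reagent in the reaction phase ⇌ reagent in the second phase, rate k1*([reagent in the reaction phase] - [reagent in the second phase]/K1) per volume of the first phase (partition coefficient = 1.46, kL = 0.00615 /s)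
    reagent in the reaction phase + target → over-reacted product (k = 0.0199 /M/s)
    substrate + target → side product (k = 0.00889 /M/s)
    substrate + reagent in the reaction phase ⇌ target (K = 33.0 /M, k = 0.0329 /M/s)

At 4.00 min the flask held substrate 14.9%, less than my 20.0%, and c on that amount gives target 29.2%. The same flask read at 10 min held substrate 2.39%, for which c gives 9.19%, and it held target 9.16%.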